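**Strategy.** Ring A of the 2,3-dihydrobenzofuran is built, not bought. Its contiguous row C7(OH)–C7a(O1)–C3a–C4(acrylate) is read as an alkoxycarbene carbon, the double bond of a cyclic enol ether and a CO ligand. A Dötz benzannulation of a pentacarbonylchromium (benzyloxy)(2,3-dihydrofuran-5-yl)carbene with trimethylsilylacetylene therefore forms C7–C6, C5–C4 and C4–C3a in one operation and delivers a 4-hydroxy-7-benzyloxy arene on the preformed trans C2/C3 diad. The precursor comes from an Evans succinate aldol lactone (a trans aryl paraconate) with C3 held at the carbinol oxidation level. The C4 hydroxyl later becomes the triflate for a Heck coupling with the lactate acrylate.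

Key step: step 10

Remark: the C3 carbinol is carried as a triisopropylsilyl ether so that it survives the acid that removes the C5 silicon; that silicon is removed before the C4 hydroxyl is triflated because an ortho-silylaryl triflate is an aryne precursor; CIP labels at C3 change with the substituent while the spatial arrangement stays that of the target; chromium complexes are written in the Cr=C=O valence-bond convention.

Step 1
Reactants: 1 (4S)-4-benzyl-1,3-oxazolidin-2-one; 2 methyl 4-chloro-4-oxobutanoate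
Product: 3 methyl 4-[(4S)-4-benzyl-2-oxo-1,3-oxazolidin-3-yl]-4-oxobutanoate
Conditions: n-BuLi, THF, −78 °C; then 2, −78 to 0 °C
Reagents that add atoms: none
Why: N-acylation of the lithiated oxazolidinone by the acid chloride (imide formation) is fast at low temperature and leaves the methyl ester untouched.

Step 2
Reactants: 3; 4 3,4-bis(benzyloxy)benzaldehyde
Product: 6 (4S)-4-benzyl-3-{[(2S,3S)-2-[3,4-bis(benzyloxy)phenyl]-5-oxooxolan-3-yl]carbonyl}-1,3-oxazolidin-2-one, via syn-aldol adduct 5 (not isolated)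
Conditions: Bu2BOTf, i-Pr2NEt, CH2Cl2, 0 °C; 4, −78 to 0 °C; H2O2, pH 7 buffer/MeOH, 0 °C; then PPTS (cat.), toluene, 50 °C
Reagents that add atoms: none
Why: Evans syn-aldol reaction of the Z-boron enolate through a chair transition state, in which the benzyl group of the auxiliary blocks one enolate face, should set the carbinol centre (S) and the alpha centre (S), and lactonisation of the gamma-hydroxy ester turns the syn aldol into the trans lactone.

Step 3
Reactants: 6
Product: 7 (2S,3S)-2-[3,4-bis(benzyloxy)phenyl]-5-oxooxolane-3-carboxylic acid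
Conditions: LiOH, H2O2, THF/H2O, 0 °C; Na2SO3; HCl to pH 2
Reagents that add atoms: hydrogen peroxide (as LiOOH), OO
Why: Hydroperoxide attacks the exocyclic imide carbonyl selectively (LiOOH auxiliary cleavage), and any lactone opened by hydroxide recloses on acidification because only the gamma-lactone is possible and the trans acid is the stable isomer.

Step 4
Reactants: 7
Product: 8 (4R,5S)-5-[3,4-bis(benzyloxy)phenyl]-4-(hydroxymethyl)oxolan-2-one
Conditions: BH3·SMe2, THF, 0 °C to rt; MeOH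
Reagents that add atoms: none
Why: Chemoselective borane reduction of a carboxylic acid through its acyloxyborane is much faster than reduction of a lactone, and the base-free medium avoids translactonisation and epimerisation.

Step 5
Reactants: 8
Product: 9 (4R,5S)-5-[3,4-bis(benzyloxy)phenyl]-4-{[(triisopropylsilyl)oxy]methyl}oxolan-2-one
Conditions: TIPSOTf, 2,6-lutidine, CH2Cl2, −78 to 0 °C
Reagents that add atoms: triisopropylsilyl trifluoromethanesulfonate, CC(C)[Si](C(C)C)(C(C)C)OS(=O)(=O)C(F)(F)F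
Why: Silyl ether formation with a silyl triflate and a hindered pyridine base is fast on a primary alcohol at low temperature and outruns acyl migration.

Step 6
Reactants: 9
Product: 10 (2S,3R)-2-[3,4-bis(benzyloxy)phenyl]-3-{[(triisopropylsilyl)oxy]methyl}-2,3-dihydrofuran-5-yl diphenyl phosphate
Conditions: KN(SiMe3)2, (PhO)2P(O)Cl, THF/HMPA, −78 °C
Reagents that add atoms: diphenyl chlorophosphate, O=P(Cl)(Oc1ccccc1)Oc1ccccc1
Why: O-Phosphorylation of the kinetic lactone enolate gives the ketene acetal phosphate; the ring CH2 is the only acidic site and C3 carries no leaving group, so the diad is not touched.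

Step 7
Reactants: 10
Product: 11 [(2S,3R)-2-[3,4-bis(benzyloxy)phenyl]-3-{[(triisopropylsilyl)oxy]methyl}-2,3-dihydrofuran-5-yl]trimethylstannane
Conditions: (Me3Sn)2, Pd(PPh3)4 (5 mol %), LiCl, THF, 65 °C
Reagents that add atoms: hexamethylditin, C[Sn](C)(C)[Sn](C)(C)C
Why: Stille-type stannylation, in which zerovalent palladium inserts into the C–O bond of the lactone-derived ketene acetal phosphate and transmetallation with the ditin is followed by reductive elimination, gives the alpha-alkoxyvinylstannane.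

Step 8
Reactants: 11; 12 chromium hexacarbonyl, Cr(CO)6
Product: 15 tetramethylammonium pentacarbonyl{[(2S,3R)-2-[3,4-bis(benzyloxy)phenyl]-3-{[(triisopropylsilyl)oxy]methyl}-2,3-dihydrofuran-5-yl]carbonyl}chromate, via vinyllithium 13 (not isolated), via lithium acylchromate 14 (not isolated)
Conditions: MeLi, THF, −78 °C; Cr(CO)6, THF, −78 °C to rt; Me4NBr, H2O, rt
Reagents that add atoms: tetramethylammonium bromide, C[N+](C)(C)C.[Br-]
Why: Tin–lithium exchange gives the alpha-alkoxyvinyllithium without deprotonating the benzyl ethers, its addition to a CO ligand is the first half of the Fischer carbene synthesis, and cation exchange gives an acylmetalate salt that can be purified.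

Step 9
Reactants: 15
Product: 17 pentacarbonyl{(benzyloxy)[(2S,3R)-2-[3,4-bis(benzyloxy)phenyl]-3-{[(triisopropylsilyl)oxy]methyl}-2,3-dihydrofuran-5-yl]methylidene}chromium, via acetoxycarbene complex 16 (not isolated)
Conditions: AcBr, CH2Cl2, −40 °C; then BnOH, −40 to 0 °C
Reagents that add atoms: benzyl alcohol, OCc1ccccc1
Why: O-Acylation of the acylmetalate gives a very electrophilic acyloxycarbene that exchanges with benzyl alcohol by addition–elimination at the carbene carbon (alkoxy exchange route to Fischer carbenes), used because benzyl halides do not alkylate acylchromates cleanly.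

Step 10
Reactants: 17; 18 trimethylsilylacetylene
Product: 20 (2S,3R)-7-(benzyloxy)-2-[3,4-bis(benzyloxy)phenyl]-5-(trimethylsilyl)-3-{[(triisopropylsilyl)oxy]methyl}-2,3-dihydro-1-benzofuran-4-ol, via tricarbonylchromium arene complex 19 (not isolated)
Conditions: 18 (3 equiv), THF, 55 °C, Ar; then air, Et2O, rt
Reagents that add atoms: none
Why: Thermal loss of one CO ligand lets 18 bind and insert into the chromium–carbene bond with its unsubstituted carbon joined to the carbene carbon (C7–C6), CO insertion at the silyl-bearing carbon gives a chromium-bound dienylketene (C5–C4), and ring A closes between the ketene carbon C4 and the enol ether carbon C3a before tautomerisation to the phenol. The closest known reaction type is the Dötz benzannulation of alkenyl(alkoxy)carbene complexes of Cr(CO)5, cyclic alpha-alkoxyvinyl complexes included, with terminal alkynes. Ring A is closed by a thermal disrotatory 6π-electrocyclisation of the Z-dienylketene. No stereocentre is formed, and the C2/C3 diad should persist because the medium is neutral and aromatisation removes only the hydrogen on C3a. The selectivities needed are the alkyne orientation and phenol formation over cyclopentannulation or arrest at a silyl vinylketene; the bulk of SiMe3 places it on C5 beside the CO-derived carbon, and an alkoxy(alkenyl)carbene on zerovalent chromium in THF favours CO insertion and cyclisation. A carbon-to-oxygen silyl shift would not matter, since step 11 removes the silicon either way.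

Step 11
Reactants: 20
Product: 21 (2S,3R)-7-(benzyloxy)-2-[3,4-bis(benzyloxy)phenyl]-3-{[(triisopropylsilyl)oxy]methyl}-2,3-dihydro-1-benzofuran-4-ol
Conditions: CF3CO2H (5 equiv), CH2Cl2, 0 °C
Reagents that add atoms: none
Why: Ipso-protodesilylation (electrophilic aromatic substitution at C5) should be fast because C5 is ortho to the C4 hydroxyl and para to O1, while the triisopropylsilyl ether and the benzyl ethers tolerate brief cold acid.

Step 12
Reactants: 21
Product: 22 (2S,3R)-7-(benzyloxy)-2-[3,4-bis(benzyloxy)phenyl]-3-{[(triisopropylsilyl)oxy]methyl}-2,3-dihydro-1-benzofuran-4-yl trifluoromethanesulfonate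
Conditions: Tf2O, pyridine, CH2Cl2, 0 °C
Reagents that add atoms: trifluoromethanesulfonic anhydride, O=S(=O)(OS(=O)(=O)C(F)(F)F)C(F)(F)F
Why: O-Sulfonylation of the only free hydroxyl, now flanked by a hydrogen at C5, gives the aryl triflate and also protects the air-sensitive hydroquinone monoether.

Step 13
Reactants: 23 (2R)-3-(3,4-dihydroxyphenyl)-2-hydroxypropanoic acid
Product: 24 methyl (2R)-3-(3,4-dihydroxyphenyl)-2-hydroxypropanoate
Conditions: MeOH, H2SO4 (cat.), 60 °C
Reagents that add atoms: methanol, CO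
Why: Fischer esterification proceeds at the carboxyl group only and does not touch the alpha stereocentre.

Step 14
Reactants: 24
Product: 25 methyl (2R)-3-[3,4-bis(benzyloxy)phenyl]-2-hydroxypropanoate
Conditions: BnBr, K2CO3, DMF, rt
Reagents that add atoms: benzyl bromide, BrCc1ccccc1
Why: Williamson etherification with a carbonate base alkylates only the phenols, which are far more acidic than the secondary alcohol, and room temperature keeps the alpha-hydroxy ester configurationally intact.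

Step 15
Reactants: 25
Product: 26 methyl (2R)-3-[3,4-bis(benzyloxy)phenyl]-2-(prop-2-enoyloxy)propanoate
Conditions: acryloyl chloride, Et3N, CH2Cl2, −20 to 0 °C
Reagents that add atoms: acryloyl chloride, C=CC(=O)Cl
Why: O-Acylation of the secondary alcohol with an acid chloride and an amine base is straightforward and retains configuration because the C–O bond is not broken.

Step 16
Reactants: 22; 26
Product: 27 methyl (2R)-3-[3,4-bis(benzyloxy)phenyl]-2-{[(2E)-3-[(2S,3R)-7-(benzyloxy)-2-[3,4-bis(benzyloxy)phenyl]-3-{[(triisopropylsilyl)oxy]methyl}-2,3-dihydro-1-benzofuran-4-yl]prop-2-enoyl]oxy}propanoate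
Conditions: Pd(OAc)2 (10 mol %), 1,3-bis(diphenylphosphino)propane, Cy2NMe, DMF, 90 °C
Reagents that add atoms: none
Why: Heck reaction of an aryl triflate with an acrylate (oxidative addition to zerovalent palladium, syn insertion, syn beta-hydride elimination) gives the E-cinnamate, and the hindered amine base and protected C3 carbinol avoid epimerisation of the lactate and reduction of the arylpalladium.

Step 17
Reactants: 27
Product: 28 methyl (2R)-3-[3,4-bis(benzyloxy)phenyl]-2-{[(2E)-3-[(2S,3R)-7-(benzyloxy)-2-[3,4-bis(benzyloxy)phenyl]-3-(hydroxymethyl)-2,3-dihydro-1-benzofuran-4-yl]prop-2-enoyl]oxy}propanoate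
Conditions: HF·pyridine, pyridine, THF, 0 °C to rt
Reagents that add atoms: none
Why: Fluoride desilylation under buffered acidic conditions frees the primary alcohol without generating an alkoxide, so oxa-Michael closure onto the neighbouring acrylate and ester exchange are avoided.

Step 18
Reactants: 28
Product: 30 (2S,3S)-7-(benzyloxy)-2-[3,4-bis(benzyloxy)phenyl]-4-[(1E)-3-{[(2R)-3-[3,4-bis(benzyloxy)phenyl]-1-methoxy-1-oxopropan-2-yl]oxy}-3-oxoprop-1-en-1-yl]-2,3-dihydro-1-benzofuran-3-carboxylic acid, via aldehyde 29 (not isolated)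
Conditions: TEMPO (20 mol %), PhI(OAc)2 (2.5 equiv), MeCN/pH 7 buffer, rt
Reagents that add atoms: water, O
Why: Nitroxyl-catalysed oxidation takes the primary alcohol through the aldehyde hydrate to the acid near neutral pH, where the alkene, esters and benzyl ethers are inert and the trans C2/C3 arrangement is the stable one.

Step 19
Reactants: 30
Product: 31 (2S,3S)-2-(3,4-dihydroxyphenyl)-4-[(1E)-3-{[(2R)-3-(3,4-dihydroxyphenyl)-1-methoxy-1-oxopropan-2-yl]oxy}-3-oxoprop-1-en-1-yl]-7-hydroxy-2,3-dihydro-1-benzofuran-3-carboxylic acid (target)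
Conditions: BCl3 (12 equiv), C6HMe5 (15 equiv), CH2Cl2, −78 °C; then CHCl3/MeOH, −78 °C; aqueous work-up at pH 3
Reagents that add atoms: none
Why: Lewis-acid debenzylation of aryl benzyl ethers with a non-basic cation scavenger works at −78 °C without a reductant, so the alkene and both esters should survive, and a C2–O1 bond that ionises can reclose to the trans ring.

**Compound list**

1 | (4S)-4-benzyl-1,3-oxazolidin-2-one | O=C1OC[C@H](Cc2ccccc2)N1 | starting material
2 | methyl 4-chloro-4-oxobutanoate | COC(=O)CCC(Cl)=O | starting material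
3 | methyl 4-[(4S)-4-benzyl-2-oxo-1,3-oxazolidin-3-yl]-4-oxobutanoate | COC(=O)CCC(=O)N1C(=O)OC[C@@H]1Cc1ccccc1 | intermediate
4 | 3,4-bis(benzyloxy)benzaldehyde | O=Cc1ccc(OCc2ccccc2)c(OCc2ccccc2)c1 | starting material
5 | methyl (3S,4S)-3-{[(4S)-4-benzyl-2-oxo-1,3-oxazolidin-3-yl]carbonyl}-4-[3,4-bis(benzyloxy)phenyl]-4-hydroxybutanoate (syn-aldol adduct, not isolated) | COC(=O)C[C@H](C(=O)N1C(=O)OC[C@@H]1Cc1ccccc1)[C@H](O)c1ccc(OCc2ccccc2)c(OCc2ccccc2)c1 | intermediate
6 | (4S)-4-benzyl-3-{[(2S,3S)-2-[3,4-bis(benzyloxy)phenyl]-5-oxooxolan-3-yl]carbonyl}-1,3-oxazolidin-2-one | O=C1C[C@H](C(=O)N2C(=O)OC[C@@H]2Cc2ccccc2)[C@@H](c2ccc(OCc3ccccc3)c(OCc3ccccc3)c2)O1 | intermediate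
7 | (2S,3S)-2-[3,4-bis(benzyloxy)phenyl]-5-oxooxolane-3-carboxylic acid | O=C1C[C@H](C(=O)O)[C@@H](c2ccc(OCc3ccccc3)c(OCc3ccccc3)c2)O1 | intermediate
8 | (4R,5S)-5-[3,4-bis(benzyloxy)phenyl]-4-(hydroxymethyl)oxolan-2-one | O=C1C[C@H](CO)[C@@H](c2ccc(OCc3ccccc3)c(OCc3ccccc3)c2)O1 | intermediate
9 | (4R,5S)-5-[3,4-bis(benzyloxy)phenyl]-4-{[(triisopropylsilyl)oxy]methyl}oxolan-2-one | O=C1C[C@H](CO[Si](C(C)C)(C(C)C)C(C)C)[C@@H](c2ccc(OCc3ccccc3)c(OCc3ccccc3)c2)O1 | intermediate
10 | (2S,3R)-2-[3,4-bis(benzyloxy)phenyl]-3-{[(triisopropylsilyl)oxy]methyl}-2,3-dihydrofuran-5-yl diphenyl phosphate | O=P(Oc1ccccc1)(Oc1ccccc1)OC1=C[C@H](CO[Si](C(C)C)(C(C)C)C(C)C)[C@@H](c2ccc(OCc3ccccc3)c(OCc3ccccc3)c2)O1 | intermediate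
11 | [(2S,3R)-2-[3,4-bis(benzyloxy)phenyl]-3-{[(triisopropylsilyl)oxy]methyl}-2,3-dihydrofuran-5-yl]trimethylstannane | C[Sn](C)(C)C1=C[C@H](CO[Si](C(C)C)(C(C)C)C(C)C)[C@@H](c2ccc(OCc3ccccc3)c(OCc3ccccc3)c2)O1 | intermediate
12 | chromium hexacarbonyl, Cr(CO)6 | O=C=[Cr](=C=O)(=C=O)(=C=O)(=C=O)=C=O | starting material
13 | [(2S,3R)-2-[3,4-bis(benzyloxy)phenyl]-3-{[(triisopropylsilyl)oxy]methyl}-2,3-dihydrofuran-5-yl]lithium (not isolated) | [Li]C1=C[C@H](CO[Si](C(C)C)(C(C)C)C(C)C)[C@@H](c2ccc(OCc3ccccc3)c(OCc3ccccc3)c2)O1 | intermediate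
14 | lithium pentacarbonyl{[(2S,3R)-2-[3,4-bis(benzyloxy)phenyl]-3-{[(triisopropylsilyl)oxy]methyl}-2,3-dihydrofuran-5-yl]carbonyl}chromate (not isolated) | [Li+].[O-]C(=[Cr](=C=O)(=C=O)(=C=O)(=C=O)=C=O)C1=C[C@H](CO[Si](C(C)C)(C(C)C)C(C)C)[C@@H](c2ccc(OCc3ccccc3)c(OCc3ccccc3)c2)O1 | intermediate
15 | tetramethylammonium pentacarbonyl{[(2S,3R)-2-[3,4-bis(benzyloxy)phenyl]-3-{[(triisopropylsilyl)oxy]methyl}-2,3-dihydrofuran-5-yl]carbonyl}chromate | C[N+](C)(C)C.[O-]C(=[Cr](=C=O)(=C=O)(=C=O)(=C=O)=C=O)C1=C[C@H](CO[Si](C(C)C)(C(C)C)C(C)C)[C@@H](c2ccc(OCc3ccccc3)c(OCc3ccccc3)c2)O1 | intermediate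
16 | pentacarbonyl{(acetyloxy)[(2S,3R)-2-[3,4-bis(benzyloxy)phenyl]-3-{[(triisopropylsilyl)oxy]methyl}-2,3-dihydrofuran-5-yl]methylidene}chromium (not isolated) | CC(=O)OC(=[Cr](=C=O)(=C=O)(=C=O)(=C=O)=C=O)C1=C[C@H](CO[Si](C(C)C)(C(C)C)C(C)C)[C@@H](c2ccc(OCc3ccccc3)c(OCc3ccccc3)c2)O1 | intermediate
17 | pentacarbonyl{(benzyloxy)[(2S,3R)-2-[3,4-bis(benzyloxy)phenyl]-3-{[(triisopropylsilyl)oxy]methyl}-2,3-dihydrofuran-5-yl]methylidene}chromium | O=C=[Cr](=C=O)(=C=O)(=C=O)(=C=O)=C(OCc1ccccc1)C1=C[C@H](CO[Si](C(C)C)(C(C)C)C(C)C)[C@@H](c2ccc(OCc3ccccc3)c(OCc3ccccc3)c2)O1 | intermediate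
18 | trimethylsilylacetylene | C#C[Si](C)(C)C | starting material
19 | tricarbonylchromium η6 complex of 20 on ring A (η6 bond not drawn, not isolated) | O=C=[Cr](=C=O)=C=O.Oc1c([Si](C)(C)C)cc(OCc2ccccc2)c2c1[C@H](CO[Si](C(C)C)(C(C)C)C(C)C)[C@@H](c1ccc(OCc3ccccc3)c(OCc3ccccc3)c1)O2 | intermediate
20 | (2S,3R)-7-(benzyloxy)-2-[3,4-bis(benzyloxy)phenyl]-5-(trimethylsilyl)-3-{[(triisopropylsilyl)oxy]methyl}-2,3-dihydro-1-benzofuran-4-ol | Oc1c([Si](C)(C)C)cc(OCc2ccccc2)c2c1[C@H](CO[Si](C(C)C)(C(C)C)C(C)C)[C@@H](c1ccc(OCc3ccccc3)c(OCc3ccccc3)c1)O2 | intermediate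
21 | (2S,3R)-7-(benzyloxy)-2-[3,4-bis(benzyloxy)phenyl]-3-{[(triisopropylsilyl)oxy]methyl}-2,3-dihydro-1-benzofuran-4-ol | Oc1ccc(OCc2ccccc2)c2c1[C@H](CO[Si](C(C)C)(C(C)C)C(C)C)[C@@H](c1ccc(OCc3ccccc3)c(OCc3ccccc3)c1)O2 | intermediate
22 | (2S,3R)-7-(benzyloxy)-2-[3,4-bis(benzyloxy)phenyl]-3-{[(triisopropylsilyl)oxy]methyl}-2,3-dihydro-1-benzofuran-4-yl trifluoromethanesulfonate | O=S(=O)(Oc1ccc(OCc2ccccc2)c2c1[C@H](CO[Si](C(C)C)(C(C)C)C(C)C)[C@@H](c1ccc(OCc3ccccc3)c(OCc3ccccc3)c1)O2)C(F)(F)F | intermediate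
23 | (2R)-3-(3,4-dihydroxyphenyl)-2-hydroxypropanoic acid | OC(=O)[C@@H](Cc1ccc(O)c(O)c1)O | starting material
24 | methyl (2R)-3-(3,4-dihydroxyphenyl)-2-hydroxypropanoate | COC(=O)[C@@H](Cc1ccc(O)c(O)c1)O | intermediate
25 | methyl (2R)-3-[3,4-bis(benzyloxy)phenyl]-2-hydroxypropanoate | COC(=O)[C@@H](Cc1ccc(OCc2ccccc2)c(OCc2ccccc2)c1)O | intermediate
26 | methyl (2R)-3-[3,4-bis(benzyloxy)phenyl]-2-(prop-2-enoyloxy)propanoate | COC(=O)[C@@H](Cc1ccc(OCc2ccccc2)c(OCc2ccccc2)c1)OC(=O)C=C | intermediate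
27 | methyl (2R)-3-[3,4-bis(benzyloxy)phenyl]-2-{[(2E)-3-[(2S,3R)-7-(benzyloxy)-2-[3,4-bis(benzyloxy)phenyl]-3-{[(triisopropylsilyl)oxy]methyl}-2,3-dihydro-1-benzofuran-4-yl]prop-2-enoyl]oxy}propanoate | COC(=O)[C@@H](Cc1ccc(OCc2ccccc2)c(OCc2ccccc2)c1)OC(=O)/C=C/c1ccc(OCc2ccccc2)c2c1[C@H](CO[Si](C(C)C)(C(C)C)C(C)C)[C@@H](c1ccc(OCc3ccccc3)c(OCc3ccccc3)c1)O2 | intermediate
28 | methyl (2R)-3-[3,4-bis(benzyloxy)phenyl]-2-{[(2E)-3-[(2S,3R)-7-(benzyloxy)-2-[3,4-bis(benzyloxy)phenyl]-3-(hydroxymethyl)-2,3-dihydro-1-benzofuran-4-yl]prop-2-enoyl]oxy}propanoate | COC(=O)[C@@H](Cc1ccc(OCc2ccccc2)c(OCc2ccccc2)c1)OC(=O)/C=C/c1ccc(OCc2ccccc2)c2c1[C@H](CO)[C@@H](c1ccc(OCc3ccccc3)c(OCc3ccccc3)c1)O2 | intermediate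
29 | methyl (2R)-3-[3,4-bis(benzyloxy)phenyl]-2-{[(2E)-3-[(2S,3S)-7-(benzyloxy)-2-[3,4-bis(benzyloxy)phenyl]-3-formyl-2,3-dihydro-1-benzofuran-4-yl]prop-2-enoyl]oxy}propanoate (not isolated) | COC(=O)[C@@H](Cc1ccc(OCc2ccccc2)c(OCc2ccccc2)c1)OC(=O)/C=C/c1ccc(OCc2ccccc2)c2c1[C@H](C=O)[C@@H](c1ccc(OCc3ccccc3)c(OCc3ccccc3)c1)O2 | intermediate
30 | (2S,3S)-7-(benzyloxy)-2-[3,4-bis(benzyloxy)phenyl]-4-[(1E)-3-{[(2R)-3-[3,4-bis(benzyloxy)phenyl]-1-methoxy-1-oxopropan-2-yl]oxy}-3-oxoprop-1-en-1-yl]-2,3-dihydro-1-benzofuran-3-carboxylic acid | COC(=O)[C@@H](Cc1ccc(OCc2ccccc2)c(OCc2ccccc2)c1)OC(=O)/C=C/c1ccc(OCc2ccccc2)c2c1[C@H](C(=O)O)[C@@H](c1ccc(OCc3ccccc3)c(OCc3ccccc3)c1)O2 | intermediate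
31 | (2S,3S)-2-(3,4-dihydroxyphenyl)-4-[(1E)-3-{[(2R)-3-(3,4-dihydroxyphenyl)-1-methoxy-1-oxopropan-2-yl]oxy}-3-oxoprop-1-en-1-yl]-7-hydroxy-2,3-dihydro-1-benzofuran-3-carboxylic acid | COC(=O)[C@@H](Cc1ccc(O)c(O)c1)OC(=O)/C=C/c1ccc(O)c2c1[C@H](C(=O)O)[C@@H](c1ccc(O)c(O)c1)O2 | target

**Step count and risk**

Total steps: 19. Longest linear sequence: 16 steps (steps 1 to 12, then 16 to 19); steps 13 to 15 make the acrylate side chain.

Steps most likely to fail:

Step 10. The alkyne insertion may stop at a chromium-bound silyl vinylketene whose geometry does not allow electrocyclisation, or CO insertion may be bypassed to give a five-membered ring. The fallback changes the two-carbon partner and with it the regiochemical logic and the removal chemistry. It sets out from 17, which is heated in THF with ethynyltributylstannane in place of 18. A stannylalkyne should insert with the tin-bearing carbon bonded to the carbene carbon and cannot give a silicon-stabilised ketene, so the benzannulation should deliver the C6-stannylated phenol F1. Protodestannylation with CF3CO2H in CH2Cl2 at 0 °C, which is easier than protodesilylation, brings the material back to the route at 21.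

Step 7. The five-membered ketene acetal phosphate 10 may hydrolyse or open before oxidative addition, and the vinylstannane may lose tin on handling. The fallback avoids both the phosphate and the stannane. It sets out from 9, which is reduced with i-Bu2AlH (CH2Cl2, −78 °C) to the lactol F2. Dehydration with MsCl and Et3N (CH2Cl2, 0 °C to rt) gives the 2,3-dihydrofuran F3, and deprotonation of its vinylic C5–H next to oxygen with t-BuLi (THF, −78 to −20 °C) gives the vinyllithium 13 directly. The route is rejoined at 13 inside step 8, and steps 6 and 7 are not needed.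

Step 19. Lewis-acid ionisation of the benzylic C2–O1 bond may be followed by capture of the cation by the scavenger (ring opening), cleavage of five ethers may stay incomplete, and HCl may add to the acrylate. The fallback exchanges the benzyl ethers for acetates before the alkene exists and sets out from 22 and 24.
- Hydrogenolysis of 22 (H2, Pd on carbon, EtOAc, rt, neutral so that the triflate stays) gives the triphenol triflate F4, and Ac2O/pyridine gives the triacetate triflate F5.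
- 24 is acetylated on its two phenols (Ac2O, 2 equiv, Et3N, THF, 0 °C) to the diacetate F6 and acylated with acryloyl chloride and i-Pr2NEt to the acrylate F7.
- Heck coupling of F5 with F7 under the conditions of step 16 gives the pentaacetate cinnamate F8, HF·pyridine the carbinol F9, and TEMPO/PhI(OAc)2 the acid F10.
- NH4OAc in aqueous MeOH at rt, which cleaves aryl acetates much faster than alkyl esters, removes the five acetates and reaches 31.

Further compounds
F1 | step 10 | (2S,3R)-7-(benzyloxy)-2-[3,4-bis(benzyloxy)phenyl]-6-(tributylstannyl)-3-{[(triisopropylsilyl)oxy]methyl}-2,3-dihydro-1-benzofuran-4-ol | Oc1cc([Sn](CCCC)(CCCC)CCCC)c(OCc2ccccc2)c2c1[C@H](CO[Si](C(C)C)(C(C)C)C(C)C)[C@@H](c1ccc(OCc3ccccc3)c(OCc3ccccc3)c1)O2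
F2 | step 7 | (4R,5S)-5-[3,4-bis(benzyloxy)phenyl]-4-{[(triisopropylsilyl)oxy]methyl}oxolan-2-ol (both anomers) | OC1C[C@H](CO[Si](C(C)C)(C(C)C)C(C)C)[C@@H](c2ccc(OCc3ccccc3)c(OCc3ccccc3)c2)O1
F3 | step 7 | (2S,3R)-2-[3,4-bis(benzyloxy)phenyl]-3-{[(triisopropylsilyl)oxy]methyl}-2,3-dihydrofuran | C1=C[C@H](CO[Si](C(C)C)(C(C)C)C(C)C)[C@@H](c2ccc(OCc3ccccc3)c(OCc3ccccc3)c2)O1
F4 | step 19 | (2S,3R)-2-(3,4-dihydroxyphenyl)-7-hydroxy-3-{[(triisopropylsilyl)oxy]methyl}-2,3-dihydro-1-benzofuran-4-yl trifluoromethanesulfonate | O=S(=O)(Oc1ccc(O)c2c1[C@H](CO[Si](C(C)C)(C(C)C)C(C)C)[C@@H](c1ccc(O)c(O)c1)O2)C(F)(F)F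
F5 | step 19 | (2S,3R)-7-(acetyloxy)-2-[3,4-bis(acetyloxy)phenyl]-3-{[(triisopropylsilyl)oxy]methyl}-2,3-dihydro-1-benzofuran-4-yl trifluoromethanesulfonate | O=S(=O)(Oc1ccc(OC(C)=O)c2c1[C@H](CO[Si](C(C)C)(C(C)C)C(C)C)[C@@H](c1ccc(OC(C)=O)c(OC(C)=O)c1)O2)C(F)(F)F
F6 | step 19 | methyl (2R)-3-[3,4-bis(acetyloxy)phenyl]-2-hydroxypropanoate | COC(=O)[C@@H](Cc1ccc(OC(C)=O)c(OC(C)=O)c1)O
F7 | step 19 | methyl (2R)-3-[3,4-bis(acetyloxy)phenyl]-2-(prop-2-enoyloxy)propanoate | COC(=O)[C@@H](Cc1ccc(OC(C)=O)c(OC(C)=O)c1)OC(=O)C=C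
F8 | step 19 | methyl (2R)-3-[3,4-bis(acetyloxy)phenyl]-2-{[(2E)-3-[(2S,3R)-7-(acetyloxy)-2-[3,4-bis(acetyloxy)phenyl]-3-{[(triisopropylsilyl)oxy]methyl}-2,3-dihydro-1-benzofuran-4-yl]prop-2-enoyl]oxy}propanoate | COC(=O)[C@@H](Cc1ccc(OC(C)=O)c(OC(C)=O)c1)OC(=O)/C=C/c1ccc(OC(C)=O)c2c1[C@H](CO[Si](C(C)C)(C(C)C)C(C)C)[C@@H](c1ccc(OC(C)=O)c(OC(C)=O)c1)O2
F9 | step 19 | methyl (2R)-3-[3,4-bis(acetyloxy)phenyl]-2-{[(2E)-3-[(2S,3R)-7-(acetyloxy)-2-[3,4-bis(acetyloxy)phenyl]-3-(hydroxymethyl)-2,3-dihydro-1-benzofuran-4-yl]prop-2-enoyl]oxy}propanoate | COC(=O)[C@@H](Cc1ccc(OC(C)=O)c(OC(C)=O)c1)OC(=O)/C=C/c1ccc(OC(C)=O)c2c1[C@H](CO)[C@@H](c1ccc(OC(C)=O)c(OC(C)=O)c1)O2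
F10 | step 19 | (2S,3S)-7-(acetyloxy)-2-[3,4-bis(acetyloxy)phenyl]-4-[(1E)-3-{[(2R)-3-[3,4-bis(acetyloxy)phenyl]-1-methoxy-1-oxopropan-2-yl]oxy}-3-oxoprop-1-en-1-yl]-2,3-dihydro-1-benzofuran-3-carboxylic acid | COC(=O)[C@@H](Cc1ccc(OC(C)=O)c(OC(C)=O)c1)OC(=O)/C=C/c1ccc(OC(C)=O)c2c1[C@H](C(=O)O)[C@@H](c1ccc(OC(C)=O)c(OC(C)=O)c1)O2
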